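Ring A is built, not substituted: its five substituents must sit in the order C4a alkyl, C8a oxygen, C8 acyl, C7 oxygen, C5 oxygen (C6 free), an order that electrophilic chemistry on phloroglucinol leaves open. The disconnection therefore cuts C8a–C8, C6–C7, C5–C6 and C8a–C4a. In one photochemical operation a diazomethyl ketone rearranges to a vinylketene that takes up a siloxyalkyne and closes ring A with every group in place. The precursor is a Z-configured 2-methoxy enone diazomethyl ketone that already carries the C4 stereocentre (phenyl, tert-butyl acetate arm); its partner is a triisopropylsiloxyalkyne bearing the ketal-masked C8 acetyl. Lactonisation, demethylation and Claisen–Schmidt condensation finish the target.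

Key step: step 10

Remarks on the design:
- Ring positions (C4a, C5 … C8a) are those of the chroman-2-one core of the target.
- The spectator ester is tert-butyl. It survives hydride removal of the auxiliary and the strong base of step 7, cannot lactonise early, and leaves in the same acid step that unmasks the acetyl group.
- The diazo group is put on by diazo transfer to a methyl ketone. No second ester has to be differentiated, and no conjugated acid chloride has to meet diazomethane.
- The benzylic centre is set once (step 2) and is not touched afterwards. Its descriptor alternates between R and S only through the sequence rule.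
- Assumption: compounds 1, 2, 4, 8, 13 and 27 are taken as commercial.

Step 1
Reactants: 1 (4R)-4-benzyl-1,3-oxazolidin-2-one; 2 phenylacetyl chloride
Product: 3 (4R)-4-benzyl-3-(phenylacetyl)-1,3-oxazolidin-2-one
Conditions: n-BuLi, THF, −78 °C; then 2, −78 → 0 °C
Reagents that add atoms: none
Why: N-Acylation of the lithiated oxazolidinone with an acid chloride is the standard loading of an Evans auxiliary and creates no stereocentre.

Step 2
Reactants: 3 (4R)-4-benzyl-3-(phenylacetyl)-1,3-oxazolidin-2-one; 4 tert-butyl bromoacetate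
Product: 5 tert-butyl (3R)-4-[(4R)-4-benzyl-2-oxo-1,3-oxazolidin-3-yl]-4-oxo-3-phenylbutanoate
Conditions: NaN(SiMe3)2, THF, −78 °C; then 4, −78 → −50 °C
Reagents that add atoms: none
Why: Evans asymmetric alkylation: the chelated Z-sodium enolate is shielded on one face by the C4 benzyl group, so the bromoacetate should enter from the opposite face and set the benzylic centre as (3R), the configuration that becomes C4 of the target.

Step 3
Reactants: 5 tert-butyl (3R)-4-[(4R)-4-benzyl-2-oxo-1,3-oxazolidin-3-yl]-4-oxo-3-phenylbutanoate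
Product: 6 tert-butyl (3R)-4-hydroxy-3-phenylbutanoate
Conditions: LiBH4, H2O (1 equiv), Et2O, 0 °C
Reagents that add atoms: none
Why: Reductive removal of the auxiliary: LiBH4 attacks the activated exocyclic imide carbonyl in preference to the hindered tert-butyl ester, hydride is too weakly basic to epimerise the α-aryl centre, and the tert-butyl ester resists lactonisation of the 4-hydroxy ester.

Step 4
Reactants: 6 tert-butyl (3R)-4-hydroxy-3-phenylbutanoate
Product: 7 tert-butyl (3R)-4-oxo-3-phenylbutanoate
Conditions: Dess–Martin periodinane, NaHCO3, CH2Cl2, 0 °C → rt; used crude at once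
Reagents that add atoms: none
Why: Dess–Martin oxidation proceeds without amine base, so the enolisable α-aryl aldehyde should be obtained with its configuration intact.

Step 5
Reactants: 8 dimethyl (1-diazo-2-oxopropyl)phosphonate
Product: 9 dimethyl (1-methoxy-2-oxopropyl)phosphonate (racemic)
Conditions: MeOH (3 equiv), Rh2(OAc)4 (1 mol %), ClCH2CH2Cl, 70 °C
Reagents that add atoms: methanol, CO
Why: Rhodium-carbenoid O–H insertion of an α-diazo-β-ketophosphonate into an alcohol is an established way to α-alkoxy phosphonates.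

Step 6
Reactants: 7 tert-butyl (3R)-4-oxo-3-phenylbutanoate; 9 dimethyl (1-methoxy-2-oxopropyl)phosphonate
Product: 10 tert-butyl (3S,4Z)-5-methoxy-6-oxo-3-phenylhept-4-enoate
Conditions: 9 (1.3 equiv), NaH (1.2 equiv), THF, 0 °C; then 7, −78 → 0 °C
Reagents that add atoms: none
Why: Horner–Wadsworth–Emmons olefination: the preformed ketophosphonate anion (no free base) should add to the aldehyde faster than it enolises it and should place the acetyl group trans to C3 (Z), the usual outcome with 2-alkoxy phosphonates and α-branched aldehydes; a minor E isomer would be removed by chromatography.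

Step 7
Reactants: 10 tert-butyl (3S,4Z)-5-methoxy-6-oxo-3-phenylhept-4-enoate
Product: 12 tert-butyl (3S,4Z)-7-diazo-5-methoxy-6-oxo-3-phenylhept-4-enoate, via trifluoroacetyl diketone 11 (not isolated)
Conditions: LiN(SiMe3)2, THF, −78 °C; CF3CO2CH2CF3, −78 °C; aq. HCl work-up; then MsN3, Et3N, H2O (1 equiv), MeCN, rt
Reagents that add atoms: methanesulfonyl azide, CS(=O)(=O)N=[N+]=[N-]
Why: Detrifluoroacetylative diazo transfer, the standard entry to α,β-unsaturated diazomethyl ketones: kinetic deprotonation occurs at the methyl group (the γ-hydrogen at C3 is trans to the carbonyl and out of reach), the enolate is trifluoroacetylated, and the activated diketone 11 accepts the diazo group with loss of the trifluoroacetyl unit.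

Step 8
Reactants: 13 ethyl pyruvate
Product: 14 ethyl 2-methyl-1,3-dioxolane-2-carboxylate
Conditions: HOCH2CH2OH, TsOH·H2O (cat.), toluene, reflux, Dean–Stark
Reagents that add atoms: ethylene glycol, OCCO
Why: Acid-catalysed ketalisation with azeotropic removal of water masks the ketone that will become the C8 acetyl group.

Step 9
Reactants: 14 ethyl 2-methyl-1,3-dioxolane-2-carboxylate
Product: 17 triisopropyl{[(2-methyl-1,3-dioxolan-2-yl)ethynyl]oxy}silane, via dibromo enolate 15 (not isolated), via lithium ynolate 16 (not isolated)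
Conditions: CH2Br2, lithium 2,2,6,6-tetramethylpiperidide (2.1 equiv), THF, −78 °C; n-BuLi, −78 °C → rt; iPr3SiOTf, −78 → 0 °C
Reagents that add atoms: dibromomethane, BrCBr; triisopropylsilyl trifluoromethanesulfonate, CC(C)[Si](OS(=O)(=O)C(F)(F)F)(C(C)C)C(C)C
Why: Kowalski ester homologation: dibromomethyllithium adds to the ester, the derived dibromo enolate 15 undergoes bromine–lithium exchange and a 1,2-shift of the dioxolanyl group to ynolate 16, and the bulky silyl triflate traps the ynolate on oxygen to give the silyl ynol ether.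

Step 10
Reactants: 12 tert-butyl (3S,4Z)-7-diazo-5-methoxy-6-oxo-3-phenylhept-4-enoate; 17 triisopropyl{[(2-methyl-1,3-dioxolan-2-yl)ethynyl]oxy}silane
Product: 22 tert-butyl (3R)-3-[2-hydroxy-6-methoxy-3-(2-methyl-1,3-dioxolan-2-yl)-4-(triisopropylsilyloxy)phenyl]-3-phenylpropanoate, via vinylketene 18 (not isolated), via vinylcyclobutenone 19 (not isolated), via dienylketene 20 (not isolated), via cyclohexadienone 21 (not isolated)
Conditions: 17 (1.3 equiv), hν (254 nm, Vycor), degassed ClCH2CH2Cl, rt; then 80 °C in the dark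
Reagents that add atoms: none
Why: Light expels N2 from 12 and the photochemical Wolff shift of the alkenyl group (forming C5–C6) gives vinylketene 18, whose ketene C=C adds to the ynol ether in a [2+2] cycloaddition to vinylcyclobutenone 19; 4π electrocyclic opening (by light or in the thermal stage) gives dienylketene 20, 6π electrocyclisation gives dienone 21, and enolisation gives the phenol. This is the photochemical variant of the Danheiser benzannulation with a siloxyalkyne as ketenophile, and the 3-methoxy vinylketene only adds a donor substituent to a known substrate class. Ring A is closed by the thermally allowed disrotatory 6π electrocyclisation of 20 (C8a–C4a), the transient four-membered ring by the [2+2] step (C8a–C8 and C6–C7). No stereocentre is created: the sp3 ring carbons of 19 and 21 are erased on opening and enolisation, and the benzylic centre is a spectator whose label changes from S to R only because the new aryl group outranks phenyl. The step needs regioselectivity in the [2+2] addition, secured by the polarisation of the ynol ether (its carbon remote from silyloxy is nucleophilic and bonds to the electrophilic ketene carbon, so the C8a hydroxyl ends between the masked acetyl and C4a), and it needs the ketene to last until capture, secured by the Z geometry, which holds the benzylic C–H away from the ketene terminus so that no 1,5-hydrogen shift can consume the ketene or destroy the stereocentre.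

Step 11
Reactants: 22 tert-butyl (3R)-3-[2-hydroxy-6-methoxy-3-(2-methyl-1,3-dioxolan-2-yl)-4-(triisopropylsilyloxy)phenyl]-3-phenylpropanoate
Product: 25 (4R)-8-acetyl-7-hydroxy-5-methoxy-4-phenyl-3,4-dihydro-2H-chromen-2-one, via desilylated diphenol 23 (not isolated), via hydroxy acid 24 (not isolated)
Conditions: Bu4NF, THF, 0 °C; then CF3CO2H/CH2Cl2 (1:1), H2O (5 equiv), anisole, rt; then toluene, 60 °C
Reagents that add atoms: water, O
Why: Fluoride cleaves the aryl silyl ether, acidolysis then removes the tert-butyl ester and the dioxolane, and the C8a phenol, held next to the acid arm, closes the six-membered ring by acid-catalysed lactonisation, while the 5-methyl ether and the non-enolisable C4 centre are untouched.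

Step 12
Reactants: 25 (4R)-8-acetyl-7-hydroxy-5-methoxy-4-phenyl-3,4-dihydro-2H-chromen-2-one
Product: 26 (4R)-8-acetyl-5,7-dihydroxy-4-phenyl-3,4-dihydro-2H-chromen-2-one
Conditions: BBr3, CH2Cl2, −78 °C → rt; then H2O
Reagents that add atoms: none
Why: Boron tribromide cleavage of an aryl methyl ether is routine for methoxy-dihydrocoumarins, and the lactone and the hydrogen-bonded acetyl group are expected to survive at low temperature.

Step 13
Reactants: 26 (4R)-8-acetyl-5,7-dihydroxy-4-phenyl-3,4-dihydro-2H-chromen-2-one; 27 3,4-dihydroxybenzaldehyde (protocatechualdehyde)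
Product: 28 (4R)-8-[(2E)-3-(3,4-dihydroxyphenyl)prop-2-enoyl]-5,7-dihydroxy-4-phenyl-3,4-dihydro-2H-chromen-2-one
Conditions: 27 (1.2 equiv), BF3·OEt2, 1,4-dioxane, rt
Reagents that add atoms: none
Why: Lewis-acid-promoted Claisen–Schmidt condensation: BF3 activates the chelated ortho-hydroxy acetophenone and the aldehyde, tolerates free phenols and the base-labile lactone, and dehydration gives the conjugated E enone, while C4 is not enolisable and is unaffected.

Compound list
1 | (4R)-4-benzyl-1,3-oxazolidin-2-one | O=C1N[C@H](Cc2ccccc2)CO1 | starting material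
2 | phenylacetyl chloride | O=C(Cl)Cc1ccccc1 | starting material
3 | (4R)-4-benzyl-3-(phenylacetyl)-1,3-oxazolidin-2-one | O=C1N(C(=O)Cc2ccccc2)[C@H](Cc2ccccc2)CO1 | intermediate
4 | tert-butyl bromoacetate | CC(C)(C)OC(=O)CBr | starting material
5 | tert-butyl (3R)-4-[(4R)-4-benzyl-2-oxo-1,3-oxazolidin-3-yl]-4-oxo-3-phenylbutanoate | CC(C)(C)OC(=O)C[C@H](c1ccccc1)C(=O)N1C(=O)OC[C@H]1Cc1ccccc1 | intermediate
6 | tert-butyl (3R)-4-hydroxy-3-phenylbutanoate | CC(C)(C)OC(=O)C[C@H](c1ccccc1)CO | intermediate
7 | tert-butyl (3R)-4-oxo-3-phenylbutanoate | CC(C)(C)OC(=O)C[C@H](c1ccccc1)C=O | intermediate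
8 | dimethyl (1-diazo-2-oxopropyl)phosphonate | CC(=O)C(=[N+]=[N-])P(=O)(OC)OC | starting material
9 | dimethyl (1-methoxy-2-oxopropyl)phosphonate (racemic) | COC(C(C)=O)P(=O)(OC)OC | intermediate
10 | tert-butyl (3S,4Z)-5-methoxy-6-oxo-3-phenylhept-4-enoate | CC(C)(C)OC(=O)C[C@H](c1ccccc1)/C=C(\OC)C(C)=O | intermediate
11 | tert-butyl (3S,4Z)-9,9,9-trifluoro-5-methoxy-6,8-dioxo-3-phenylnon-4-enoate (trifluoroacetyl diketone; not isolated) | CC(C)(C)OC(=O)C[C@H](c1ccccc1)/C=C(\OC)C(=O)CC(=O)C(F)(F)F | intermediate
12 | tert-butyl (3S,4Z)-7-diazo-5-methoxy-6-oxo-3-phenylhept-4-enoate | CC(C)(C)OC(=O)C[C@H](c1ccccc1)/C=C(\OC)C(=O)C=[N+]=[N-] | intermediate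
13 | ethyl pyruvate | CCOC(=O)C(C)=O | starting material
14 | ethyl 2-methyl-1,3-dioxolane-2-carboxylate | CCOC(=O)C1(C)OCCO1 | intermediate
15 | lithium 2,2-dibromo-1-(2-methyl-1,3-dioxolan-2-yl)ethenolate (dibromo enolate; not isolated) | [Li+].[O-]C(=C(Br)Br)C1(C)OCCO1 | intermediate
16 | lithium 2-(2-methyl-1,3-dioxolan-2-yl)ethyn-1-olate (lithium ynolate; not isolated) | [Li+].[O-]C#CC1(C)OCCO1 | intermediate
17 | triisopropyl{[(2-methyl-1,3-dioxolan-2-yl)ethynyl]oxy}silane | CC1(C#CO[Si](C(C)C)(C(C)C)C(C)C)OCCO1 | intermediate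
18 | tert-butyl (3S,4Z)-5-methoxy-7-oxo-3-phenylhepta-4,6-dienoate (vinylketene; not isolated) | CC(C)(C)OC(=O)C[C@H](c1ccccc1)/C=C(\OC)C=C=O | intermediate
19 | tert-butyl (3S,4Z)-5-methoxy-5-[3-(2-methyl-1,3-dioxolan-2-yl)-4-oxo-2-(triisopropylsilyloxy)cyclobut-2-en-1-yl]-3-phenylpent-4-enoate (vinylcyclobutenone; both epimers at the ring carbon; not isolated) | CC(C)(C)OC(=O)C[C@H](c1ccccc1)/C=C(\OC)C1C(=O)C(C2(C)OCCO2)=C1O[Si](C(C)C)(C(C)C)C(C)C | intermediate
20 | tert-butyl (3S,4Z,6E)-5-methoxy-8-(2-methyl-1,3-dioxolan-2-yl)-9-oxo-3-phenyl-7-(triisopropylsilyloxy)nona-4,6,8-trienoate (dienylketene; not isolated) | CC(C)(C)OC(=O)C[C@H](c1ccccc1)/C=C(\OC)/C=C(/O[Si](C(C)C)(C(C)C)C(C)C)C(=C=O)C1(C)OCCO1 | intermediate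
21 | tert-butyl (3S)-3-[2-methoxy-5-(2-methyl-1,3-dioxolan-2-yl)-6-oxo-4-(triisopropylsilyloxy)cyclohexa-2,4-dien-1-yl]-3-phenylpropanoate (cyclohexadienone; both epimers at the ring carbon; not isolated) | CC(C)(C)OC(=O)C[C@H](c1ccccc1)C1C(OC)=CC(O[Si](C(C)C)(C(C)C)C(C)C)=C(C2(C)OCCO2)C1=O | intermediate
22 | tert-butyl (3R)-3-[2-hydroxy-6-methoxy-3-(2-methyl-1,3-dioxolan-2-yl)-4-(triisopropylsilyloxy)phenyl]-3-phenylpropanoate | CC(C)(C)OC(=O)C[C@H](c1ccccc1)c1c(OC)cc(O[Si](C(C)C)(C(C)C)C(C)C)c(C2(C)OCCO2)c1O | intermediate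
23 | tert-butyl (3R)-3-[2,4-dihydroxy-6-methoxy-3-(2-methyl-1,3-dioxolan-2-yl)phenyl]-3-phenylpropanoate (desilylated diphenol; not isolated) | CC(C)(C)OC(=O)C[C@H](c1ccccc1)c1c(OC)cc(O)c(C2(C)OCCO2)c1O | intermediate
24 | (3R)-3-(3-acetyl-2,4-dihydroxy-6-methoxyphenyl)-3-phenylpropanoic acid (hydroxy acid; not isolated) | OC(=O)C[C@H](c1ccccc1)c1c(OC)cc(O)c(C(C)=O)c1O | intermediate
25 | (4R)-8-acetyl-7-hydroxy-5-methoxy-4-phenyl-3,4-dihydro-2H-chromen-2-one | O=C1C[C@H](c2ccccc2)c2c(OC)cc(O)c(C(C)=O)c2O1 | intermediate
26 | (4R)-8-acetyl-5,7-dihydroxy-4-phenyl-3,4-dihydro-2H-chromen-2-one | O=C1C[C@H](c2ccccc2)c2c(O)cc(O)c(C(C)=O)c2O1 | intermediate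
27 | 3,4-dihydroxybenzaldehyde (protocatechualdehyde) | O=Cc1ccc(O)c(O)c1 | starting material
28 | (4R)-8-[(2E)-3-(3,4-dihydroxyphenyl)prop-2-enoyl]-5,7-dihydroxy-4-phenyl-3,4-dihydro-2H-chromen-2-one | O=C1C[C@H](c2ccccc2)c2c(O)cc(O)c(C(=O)/C=C/c3ccc(O)c(O)c3)c2O1 | target

Total step count: 13. Longest linear sequence: 10 steps (steps 1, 2, 3, 4, 6, 7, 10, 11, 12, 13).

Steps most likely to fail

Step 10. Capture of the short-lived vinylketene by the hindered ynol ether may lose to ketene dimerisation or to acylation of the product phenol, and the electrocyclic cascade may stall at the cyclobutenone stage. The fallback gives up the annulation and takes ring A from the aromatic pool, with the auxiliary setting C4. It sets out from 1, which is N-acylated with cinnamoyl chloride (n-BuLi, THF, −78 °C) to give (4R)-4-benzyl-3-[(2E)-3-phenylprop-2-enoyl]-1,3-oxazolidin-2-one F1. Copper-mediated conjugate addition of 2,4,6-trimethoxyphenylmagnesium bromide (CuBr·SMe2, THF, −40 °C) to the chelated s-cis imide, on the face away from the benzyl group, should give (4R)-4-benzyl-3-[(3R)-3-phenyl-3-(2,4,6-trimethoxyphenyl)propanoyl]-1,3-oxazolidin-2-one F2. BBr3 (CH2Cl2, −78 °C → rt, then warming with TsOH in toluene) cleaves the three methyl ethers, and an ortho phenol displaces the auxiliary to give (4R)-5,7-dihydroxy-4-phenyl-3,4-dihydro-2H-chromen-2-one F3. Friedel–Crafts acetylation (Ac2O, AlCl3, ClCH2CH2Cl, 75 °C) and separation from the 6-acetyl isomer then give 26, where the route resumes at step 13. This fallback no longer guarantees the C8 position of the acyl group.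

Step 6. The phosphonate anion may enolise the α-aryl aldehyde before adding to it, which would erode the configuration at C3, and the olefination may give an incomplete Z preference. The fallback forms the C4–C5 bond without base and sets out from 7. Methoxyacetone is silylated (Me3SiCl, Et3N, NaI, MeCN) to [(1-methoxyprop-1-en-2-yl)oxy]trimethylsilane F4. A Mukaiyama aldol addition of this enol ether to 7 (BF3·OEt2, CH2Cl2, −78 °C) gives tert-butyl (3R)-4-hydroxy-5-methoxy-6-oxo-3-phenylheptanoate F5 as a mixture of diastereomers at C4 and C5, in which C3 is no longer next to a carbonyl group. Mesylation and E1cB elimination (MsCl, Et3N, then DBU, CH2Cl2, 0 °C) lead to the thermodynamically preferred enone 10, where the route resumes at step 7.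

Step 13. Under Lewis acid the 7-hydroxyl may add to the new enone (flavanone closure), and the unprotected catechol aldehyde may oligomerise or oxidise, so that conversion stays low. The fallback runs the condensation in the classical basic mode with methyl-protected partners and sets out from 25. Compound 25 and 3,4-dimethoxybenzaldehyde in KOH/EtOH (the lactone opens to a phenolate carboxylate that tolerates base) give, after acidification, (3R)-3-{3-[(2E)-3-(3,4-dimethoxyphenyl)prop-2-enoyl]-2,4-dihydroxy-6-methoxyphenyl}-3-phenylpropanoic acid F6. Warming with TsOH in toluene recloses the lactone to (4R)-8-[(2E)-3-(3,4-dimethoxyphenyl)prop-2-enoyl]-7-hydroxy-5-methoxy-4-phenyl-3,4-dihydro-2H-chromen-2-one F7. BBr3 (CH2Cl2, −78 °C → rt) then cleaves all three methyl ethers and gives 28 directly, so step 12 is not needed.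

Further compounds
F1 | step 10 | (4R)-4-benzyl-3-[(2E)-3-phenylprop-2-enoyl]-1,3-oxazolidin-2-one | O=C1N(C(=O)/C=C/c2ccccc2)[C@H](Cc2ccccc2)CO1
F2 | step 10 | (4R)-4-benzyl-3-[(3R)-3-phenyl-3-(2,4,6-trimethoxyphenyl)propanoyl]-1,3-oxazolidin-2-one | O=C1N(C(=O)C[C@H](c2ccccc2)c2c(OC)cc(OC)cc2OC)[C@H](Cc2ccccc2)CO1
F3 | step 10 | (4R)-5,7-dihydroxy-4-phenyl-3,4-dihydro-2H-chromen-2-one | O=C1C[C@H](c2ccccc2)c2c(O)cc(O)cc2O1
F4 | step 6 | [(1-methoxyprop-1-en-2-yl)oxy]trimethylsilane (E/Z mixture) | COC=C(C)O[Si](C)(C)C
F5 | step 6 | tert-butyl (3R)-4-hydroxy-5-methoxy-6-oxo-3-phenylheptanoate (mixture at C4 and C5) | CC(C)(C)OC(=O)C[C@H](c1ccccc1)C(O)C(OC)C(C)=O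
F6 | step 13 | (3R)-3-{3-[(2E)-3-(3,4-dimethoxyphenyl)prop-2-enoyl]-2,4-dihydroxy-6-methoxyphenyl}-3-phenylpropanoic acid | OC(=O)C[C@H](c1ccccc1)c1c(OC)cc(O)c(C(=O)/C=C/c2ccc(OC)c(OC)c2)c1O
F7 | step 13 | (4R)-8-[(2E)-3-(3,4-dimethoxyphenyl)prop-2-enoyl]-7-hydroxy-5-methoxy-4-phenyl-3,4-dihydro-2H-chromen-2-one | O=C1C[C@H](c2ccccc2)c2c(OC)cc(O)c(C(=O)/C=C/c3ccc(OC)c(OC)c3)c2O1
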